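The data come from a simulation for substances that don't exist, noise included.

In this closed, stirred vessel we follow a gap: the share of the substrate charged that is lost but not read as target.

| setting | Thursday's | Sunday's | flask |
|---|---|---|---|
| substrate | 2 M | 2 M | 2.0 M |
| reagent | 2 M | 2 M | 2.00 M |
| capture agent | 0.20 M | 0.20 M | 0.200 M |
| free catalyst | 100 mM | 100 mM | 100 mM |
| second catalyst | 150 mM | 330 mM | 220 mM |
| added ligand | 340 mM | 340 mM | 340 mM |
| remark | run made earlier | run made earlier |  |

| run | time / min | target / % | substrate / % |
|---|---|---|---|
| Thursday's | 0.667 | 10 | 76 |
| Thursday's | 2.00 | 33 | 50 |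
| Thursday's | 3.00 | 47 | 36 |
| Thursday's | 5.00 | 69 | 16 |
| Thursday's | 8.00 | 78 | 7 |
| Thursday's | 10.0 | 85 | 2 |
| Thursday's | 12.0 | 87 | 1 |
| Sunday's | 1.50 | 32 | 59 |
| Sunday's | 3.00 | 58 | 36 |
| Sunday's | 5.00 | 72 | 18 |
| Sunday's | 6.00 | 80 | 12 |
| Sunday's | 8.00 | 85 | 8 |
| Sunday's | 10.0 | 88 | 3 |
| Sunday's | 12.0 | 93 | 2 |

(each reading ± 1.5 percentage points)

1. apparent order in free catalyst when 50% of the substrate are converted (percent change of the rate of making target for one percent more free catalyst charged)
2. apparent order in reagent when 50% of the substrate are converted (percent change of the rate of making target for one percent more reagent charged)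

- no earlier run changes the charge of free catalyst; that part of a forecast is a guess
- "the catalyst" is free catalyst with its forms; second catalyst is a second catalyst
- no earlier run changes the charge of reagent; that part of a forecast is a guess

Does second catalyst touch the loss of substrate? Thursday's and Sunday's flasks both read 36% substrate at 3.00 min. So we read one pseudo-first-order constant from them, 0.341 min⁻¹. This flask should then reach 50% conversion after 2.04 min.

How fast does the gap drain? At 3.00 min it stands at 17.0% on Thursday and 6.00% on Sunday. Around then the readings show target rising at about 0.120 min⁻¹ on Thursday and 0.114 min⁻¹ on Sunday, as fractions of the charge. Target rate over gap is our drain constant. We take it as proportional to second catalyst and average the two runs, which gives 1.15 min⁻¹ for this flask.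

Does a faster drain raise the target rate at that moment? Our first answer is no, since a balanced gap passes on what it receives. Going round once more, we put the filling back in. With drain constant times time at 2.35, the gap is not fully balanced, and one percent more drain gives 0.136 percent more rate. If reagent acts wholly on the drain, that is our order in reagent, which is a guess. Our order in free catalyst is a guess of 1.

The forecast says 1 for free catalyst and 0 for reagent: “So reagent order is about 0 even if it acts downstream”. We differ from it on reagent.

The flask gives 1.2 for free catalyst and 0.21 for reagent.

    substrate + free catalyst → free catalyst + open intermediate (k = 0.170 M⁻¹ s⁻¹)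
    second catalyst + open intermediate ⇌ catalyst intermediate (K = 0.510 M⁻¹, k = 0.580 M⁻¹ s⁻¹)
    reagent + catalyst intermediate → second catalyst + target (k = 0.280 M⁻¹ s⁻¹)
    free catalyst + added ligand ⇌ idle complex (K = 7.40 M⁻¹, k = 0.680 M⁻¹ s⁻¹)
    open intermediate + capture agent → trapped intermediate (k = 0.00740 M⁻¹ s⁻¹)

In this flask at 1.90 min, open intermediate is made at 0.947 of the rate at which it is used up, each step taken net. With our drain constant, the rate of making target at 3.46 min over that at 1.95 min comes to 0.707, and this flask gives 0.62. Scaled to Sunday's second catalyst, the constant gives a gap of 12.9% at 1.50 min, and Sunday's readings show 9.00%.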